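**Target note:** Glycyrrhizaisoflavone B (5‑OMe, 7‑OH, 3'‑OH isoflavone with a 4',5'‑fused 2,2‑dimethylchromene) has no stereocentres, so there is no configuration to set.
**Assumption:** in step 2 the acylation of 5‑methoxyresorcinol at C2 (flanked by OMe and OH) is the major pathway. The C4 isomer is separable by chromatography.

## Retrosynthetic overview
1. The chromone γ‑pyranone is cut back to a 2'‑hydroxydeoxybenzoin (C2 introduced as a formyl carbon, Wähälä‑type cyclisation).
2. The deoxybenzoin is cut at the aryl ketone into C2v‑symmetric 5‑methoxyresorcinol and an arylacetic acid. Acylation at the homotopic C2/C6 positions differentiates the OMe and OH flanks and sets the 5‑OMe/7‑OH pattern directly.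
3. The arylacetic acid carries the chromene, which is cut back to 3,4‑dihydroxyphenylacetic acid plus prenal (ortho‑quinone‑methide oxa‑6π annulation).
4. Ring order: B‑ring dimethylpyran, then the A‑ring ketone C–C bond, then the chromone pyranone.

## Forward route

**Step 1**
Reactants: **1** 3,4‑dihydroxyphenylacetic acid; **2** 3‑methylbut‑2‑enal (prenal)
Product: **3** 2‑(8‑hydroxy‑2,2‑dimethyl‑2H‑chromen‑6‑yl)acetic acid
Conditions: pyridine, 110 °C, sealed tube, Ar, 24 h
Reagents that add atoms: none
Why: Pyridine‑mediated condensation of the phenol ortho carbon with the enal gives an o‑quinone methide, which undergoes 6π‑oxa‑electrocyclisation to the 2,2‑dimethyl‑2H‑chromene (named reaction type: chromene annulation). The unhindered ortho C–H (C6 of the catechol) reacts in preference to C3, which is flanked by OH and the CH2CO2H side chain, so the free 8‑OH ends up next to the ring oxygen as required. No stereocentre is formed.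

**Step 2**
Reactants: **3** the chromene acid; **4** 5‑methoxyresorcinol (3,5‑dihydroxyanisole)
Product: **5** 1‑(2,4‑dihydroxy‑6‑methoxyphenyl)‑2‑(8‑hydroxy‑2,2‑dimethyl‑2H‑chromen‑6‑yl)ethan‑1‑one
Conditions: BF3·OEt2 (neat, 5–6 equiv), 70 °C, 2 h; then aq. NaOAc work‑up
Reagents that add atoms: none
Why: BF3‑promoted Friedel–Crafts/Hoesch‑type acylation takes place at the ring position ortho to a phenol OH, stabilised as a BF2 chelate. Acylation at the homotopic C2/C6 sites of the C2v‑symmetric resorcinol ether creates the 2'‑OH/6'‑OMe/4'‑OH pattern (later 7‑OH/5‑OMe) in one operation. **Proposed new method:** the regiochemical differentiation of OMe versus OH flanks is the accepted gamble, with no protecting groups. The closest known reaction is BF3‑mediated acylation of phloroglucinol or 3,5‑dimethoxyphenol with arylacetic acids (e.g. DOPAC with phloroglucinol to give orobol deoxybenzoins). Moderate BF3 temperature and short time are used to protect the acid‑labile chromene.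

**Step 3**
Reactants: **5** deoxybenzoin
Product: **6** Glycyrrhizaisoflavone B (target)
Conditions: BF3·OEt2, DMF, MsCl, 50–55 °C, 3 h; then pour into aq. NaOAc/H2O, 60 °C, 1 h
Reagents that add atoms: DMF, CN(C)C=O (its formyl carbon becomes C2 of the chromone); MsCl, CS(=O)(=O)Cl, activates DMF and leaves no atoms in the product
Why: This is the Wähälä BF3/DMF/MsCl isoflavone annulation. The BF2‑chelated deoxybenzoin is C‑formylated at the active methylene by the Vilsmeier‑type reagent. The 2'‑OH then closes onto the iminium/formyl carbon and eliminates to the chromone, tolerating free phenols. No stereocentre is involved.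

## Checks
- **Structure:** 6 has a chromone with 5‑OMe and 7‑OH. Its C3 aryl is a benzene ring bearing a 3'‑OH and a 4',5'‑fused 2,2‑dimethyl‑2H‑chromene, with the pyran O on C4' and the CH=CH on C5'. This matches the target SMILES.
- **Atom count:** 3 (C10, from 1 + 2, minus H2O) + 4 → 5 (minus H2O); 5 + one formyl carbon → 6 (net loss of H2O, and of H2 by oxidation level via the Vilsmeier pathway).
- **Functional groups:** the chromene C=C and the free phenols survive mildly acidic BF3 at ≤70 °C. The carboxylic acid is consumed in step 2. The 5‑OMe survives because BF3 at ≤70 °C is not demethylating under these conditions.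
- **Stereocentres:** none in the target, so none are set or scrambled.

## Compound list
1 | 3,4‑dihydroxyphenylacetic acid | OC(=O)Cc1ccc(O)c(O)c1 | starting material
2 | 3‑methylbut‑2‑enal (prenal) | CC(C)=CC=O | starting material
3 | 2‑(8‑hydroxy‑2,2‑dimethyl‑2H‑chromen‑6‑yl)acetic acid | OC(=O)Cc1cc(O)c2OC(C)(C)C=Cc2c1 | intermediate
4 | 5‑methoxyresorcinol | COc1cc(O)cc(O)c1 | starting material
5 | 1‑(2,4‑dihydroxy‑6‑methoxyphenyl)‑2‑(8‑hydroxy‑2,2‑dimethyl‑2H‑chromen‑6‑yl)ethanone | COc1cc(O)cc(O)c1C(=O)Cc1cc(O)c2OC(C)(C)C=Cc2c1 | intermediate
6 | Glycyrrhizaisoflavone B (achiral) | COc1cc(O)cc2occ(-c3cc(O)c4OC(C)(C)C=Cc4c3)c(=O)c12 | target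

## Totals
Total steps: 3. Longest linear sequence: 3.

## Three steps most likely to fail
1. **Step 2 (regiochemistry and chromene acid‑lability).** Risks are C4 versus C2 acylation and chromene oligomerisation in BF3.
   - Fallback: a different strategy, Suzuki–Miyaura coupling. 3‑Iodo‑7‑benzyloxy‑5‑methoxychromone (from 2‑hydroxy‑4‑benzyloxy‑6‑methoxyacetophenone, DMF‑DMA, then I2) is coupled with a protected 8‑hydroxychromen‑6‑yl boronate. Deprotection then gives the target with unambiguous A‑ring regiochemistry.
2. **Step 1 (catechol annulation).** Risks are catechol oxidation in hot pyridine and the minor C3 annulation isomer.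
   - Fallback: start from homovanillic acid (4‑hydroxy‑3‑methoxyphenylacetic acid), which has only one free ortho site. Annulate with prenal, then remove the aryl methyl ether by nucleophilic demethylation (NaSEt, DMF) to give 3 unambiguously.
3. **Step 3 (cyclisation in the presence of the chromene).** Risks are acid‑promoted chromene degradation and phenol O‑mesylation.
   - Fallback: make the chromone without strong acid. Convert 5 to its enaminone with DMF‑DMA (pyridine, 90 °C, free phenols transiently protected as TMS ethers), then cyclise with mild aqueous acid (I2/pyridine, or PPTS). A further alternative is an oxidative 1,2‑aryl migration of a chalcone/flavanone precursor (hypervalent‑iodine rearrangement).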